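**Retrosynthetic overview**

1. The target is all-E (2R,3R,2'R,3'R)-nostoxanthin 3'-(hydrogen sulfate). The last disconnection is the C10'–C11' C(sp2)–C(sp2) bond, formed in the final step by a protecting-group-free Suzuki–Miyaura union of a C26 heptaenyl pinacol boronate (ring A, free diol) with a C14 dienyl iodide (ring B, free C2' hydroxyl, C3' sulfate).
2. Enabling feature: C10'–C11' (like C10–C11) is the single bond of an E,E-diene junction between the trisubstituted C9'=C10' and the disubstituted C11'=C12' alkene. The C11–C11' pentaene between the two junctions is C2-symmetric, and ring A and ring B are the same (2R,3R)-2,3-dihydroxy-1,1,5-trimethylcyclohex-5-ene, differing only in the C3' sulfate. One C14 iodide therefore serves both ends and one symmetric C12 bis-boronate is the linchpin.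
3. The C26 boronate comes from mono-coupling of the diol iodide with excess bis-boronate (twofold boron–Wittig on the C10 trienedial). The sulfated iodide comes from site-selective O-sulfation of the same diol iodide at the unhindered C3 hydroxyl.
4. C14 iodide: side chain by reductive triflation, Mizoroki–Heck reaction with methyl vinyl ketone, ketone-to-alkyne conversion and zirconium-catalysed carboalumination/iodination; trans-diol by Jacobsen epoxidation of a cyclohexa-2,4-dienone and anti hydrolysis.
5. Rings: no carbocycle is closed. Both six-membered rings are the dearomatized ring of 2,6-dimethylphenol (step 1); the only ring formed is the oxirane of step 2, opened in step 3.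

Key step: step 13

Remark (assumption): the hydrogen sulfate is carried as its sodium salt (16, 22) and protonated only in the last work-up. Carotenoid numbering is used for the chain; ring A is the unsulfated ring, ring B the sulfated ring.

**Route**

Step 1
Reactants: 1 2,6-dimethylphenol
Product: 3 2,6,6-trimethylcyclohexa-2,4-dien-1-one, via sodium 2,6-dimethylphenoxide 2 (not isolated)
Conditions: NaH, toluene, 0 → 23 °C; then MeI, 60 °C
Reagents that add atoms: methyl iodide, CI
Why: Alkylative dearomatization (ortho C-methylation of a phenoxide): the tight sodium ion pair in toluene directs methyl iodide to the ortho carbon, and because that carbon already carries a methyl group the dienone cannot rearomatize; O-methylation is the expected competing path and the anisole should be separable by distillation.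

Step 2
Reactants: 3 2,6,6-trimethylcyclohexa-2,4-dien-1-one
Product: 4 (4S,5R)-4,5-epoxy-2,6,6-trimethylcyclohex-2-en-1-one
Conditions: (S,S)-(salen)MnCl [chloromanganese complex, trivalent manganese, of (S,S)-N,N'-bis(3,5-di-tert-butylsalicylidene)cyclohexane-1,2-diamine] (5 mol %), N-methylmorpholine N-oxide, mCPBA, CH2Cl2, −78 °C
Reagents that add atoms: 3-chloroperoxybenzoic acid (mCPBA), OOC(=O)c1cccc(Cl)c1
Why: Jacobsen–Katsuki epoxidation: the electrophilic oxo-manganese species should take the distal cis-disubstituted C4=C5 alkene (not the electron-poor C2=C3 enone alkene), and since this alkene sits between a conjugating vinyl carbon and a gem-dimethyl carbon exactly as in 2,2-dimethyl-2H-chromenes, the (S,S)-ligand is expected to set both new stereocentres as (4S,5R).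

Step 3
Reactants: 4 (4S,5R)-4,5-epoxy-2,6,6-trimethylcyclohex-2-en-1-one
Product: 5 (4R,5R)-4,5-dihydroxy-2,6,6-trimethylcyclohex-2-en-1-one
Conditions: HClO4 (cat.), THF/H2O (3:1), 0 → 23 °C
Reagents that add atoms: water, O
Why: Acid-catalysed anti (SN2-like) epoxide hydrolysis: water should attack the allylic C4 because C5 is neopentyl (next to the quaternary carbon), so C4 is inverted and C5 untouched, which gives the trans-(4R,5R)-diol.

Step 4
Reactants: 5 (4R,5R)-4,5-dihydroxy-2,6,6-trimethylcyclohex-2-en-1-one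
Product: 6 (4R,5R)-4,5-bis(tert-butyldimethylsilyloxy)-2,6,6-trimethylcyclohex-2-en-1-one
Conditions: TBSOTf (2.6 equiv), 2,6-lutidine, CH2Cl2, −40 → 23 °C
Reagents that add atoms: tert-butyldimethylsilyl trifluoromethanesulfonate, CC(C)(C)[Si](C)(C)OS(=O)(=O)C(F)(F)F
Why: Silyl triflate silylation is reactive enough for the neopentyl C5 hydroxyl, and the enone has no α-hydrogen that the weak base could remove.

Step 5
Reactants: 6 (4R,5R)-4,5-bis(tert-butyldimethylsilyloxy)-2,6,6-trimethylcyclohex-2-en-1-one
Product: 8 (4R,5R)-4,5-bis(tert-butyldimethylsilyloxy)-2,6,6-trimethylcyclohex-1-en-1-yl trifluoromethanesulfonate, via lithium enolate 7 (not isolated)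
Conditions: LiBH(s-Bu)3 (1.1 equiv), THF, −78 °C; then PhNTf2, −78 → 23 °C
Reagents that add atoms: N-phenylbis(trifluoromethanesulfonimide), O=S(=O)(N(c1ccccc1)S(=O)(=O)C(F)(F)F)C(F)(F)F
Why: Conjugate reduction with enolate trapping: the bulky borohydride should add 1,4 to the β-unsubstituted enone whose carbonyl is shielded by the gem-dimethyl and α-methyl groups, giving the C1–C2 enolate regiospecifically, and O-triflation fixes the tetrasubstituted alkenyl triflate without touching the carbinol centres.

Step 6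
Reactants: 8 (4R,5R)-4,5-bis(tert-butyldimethylsilyloxy)-2,6,6-trimethylcyclohex-1-en-1-yl trifluoromethanesulfonate; 9 methyl vinyl ketone (but-3-en-2-one)
Product: 10 (E)-4-[(4R,5R)-4,5-bis(tert-butyldimethylsilyloxy)-2,6,6-trimethylcyclohex-1-en-1-yl]but-3-en-2-one
Conditions: Pd(OAc)2 (10 mol %), PPh3 (20 mol %), Et3N, DMF, 70 °C
Reagents that add atoms: none
Why: Mizoroki–Heck reaction: oxidative addition of the alkenyl triflate, syn insertion of the unhindered terminal alkene of 9 and syn β-hydride elimination should give the E-dienone (a 2,3-dioxygenated β-ionone), with the silyl ethers inert.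

Step 7
Reactants: 10 (E)-4-[(4R,5R)-4,5-bis(tert-butyldimethylsilyloxy)-2,6,6-trimethylcyclohex-1-en-1-yl]but-3-en-2-one
Product: 12 (4R,5R)-1-[(E)-but-1-en-3-yn-1-yl]-4,5-bis(tert-butyldimethylsilyloxy)-2,6,6-trimethylcyclohex-1-ene, via diethyl enol phosphate 11 (not isolated)
Conditions: LiN(i-Pr)2 (1.1 equiv), THF, −78 °C; ClP(O)(OEt)2; then LiN(i-Pr)2 (2.2 equiv), −78 → 23 °C; H2O
Reagents that add atoms: none
Why: Methyl ketone to terminal alkyne by the enol phosphate route: kinetic deprotonation on the methyl side, O-phosphorylation and base-induced elimination of diethyl phosphate give the alkyne, leaving the E-alkene and silyl ethers untouched.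

Step 8
Reactants: 12 (4R,5R)-1-[(E)-but-1-en-3-yn-1-yl]-4,5-bis(tert-butyldimethylsilyloxy)-2,6,6-trimethylcyclohex-1-ene
Product: 14 (4R,5R)-4,5-bis(tert-butyldimethylsilyloxy)-1-[(1E,3E)-4-iodo-3-methylbuta-1,3-dien-1-yl]-2,6,6-trimethylcyclohex-1-ene, via alkenyldimethylalane 13 (not isolated)
Conditions: AlMe3 (3 equiv), Cp2ZrCl2 (0.5 equiv), CH2Cl2, 23 °C; then I2, THF, −30 → 0 °C
Reagents that add atoms: trimethylaluminium, C[Al](C)C; iodine, II
Why: Negishi zirconium-catalysed carboalumination: syn addition of methyl and aluminium across the terminal alkyne places the methyl on the internal carbon, and iodinolysis of the C–Al bond with retention gives the E-trisubstituted alkenyl iodide.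

Step 9
Reactants: 14 (4R,5R)-4,5-bis(tert-butyldimethylsilyloxy)-1-[(1E,3E)-4-iodo-3-methylbuta-1,3-dien-1-yl]-2,6,6-trimethylcyclohex-1-ene
Product: 15 (1R,2R)-4-[(1E,3E)-4-iodo-3-methylbuta-1,3-dien-1-yl]-3,3,5-trimethylcyclohex-4-ene-1,2-diol
Conditions: Bu4NF, THF, 23 → 45 °C
Reagents that add atoms: none
Why: Fluoride-driven desilylation (Si–F bond formation) frees both hydroxyls, and the dienyl iodide carries no hydrogen that would allow elimination under these conditions.

Step 10
Reactants: 15 (1R,2R)-4-[(1E,3E)-4-iodo-3-methylbuta-1,3-dien-1-yl]-3,3,5-trimethylcyclohex-4-ene-1,2-diol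
Product: 16 sodium (1R,2R)-2-hydroxy-4-[(1E,3E)-4-iodo-3-methylbuta-1,3-dien-1-yl]-3,3,5-trimethylcyclohex-4-en-1-yl sulfate
Conditions: SO3·pyridine (1.2 equiv), pyridine/DMF, 0 °C; then aq NaHCO3
Reagents that add atoms: sulfur trioxide–pyridine complex, [O-]S(=O)(=O)[n+]1ccccc1; sodium hydrogen carbonate, [Na+].OC([O-])=O
Why: O-sulfation with the SO3–pyridine complex should occur at the secondary hydroxyl flanked by CH2 (carotenoid C3) and spare the neopentyl hydroxyl next to the gem-dimethyl carbon (C2), with limiting reagent and low temperature securing mono-sulfation.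

Step 11
Reactants: 17 (2E,4E,6E)-2,7-dimethylocta-2,4,6-trienedial; 18 bis(4,4,5,5-tetramethyl-1,3,2-dioxaborolan-2-yl)methane
Product: 20 (1E,3E,5E,7E,9E)-3,8-dimethyl-1,10-bis(4,4,5,5-tetramethyl-1,3,2-dioxaborolan-2-yl)deca-1,3,5,7,9-pentaene, via lithiated bis(pinacolboryl)methane 19 (not isolated)
Conditions: 18 (2.4 equiv), lithium 2,2,6,6-tetramethylpiperidide (LiTMP, 2.4 equiv), THF, 0 °C; then 17, −78 → 23 °C
Reagents that add atoms: none
Why: Boron–Wittig olefination: the α-boryl carbanion adds to each aldehyde and syn B–O elimination from the β-alkoxy gem-diboronate should give the trans-alkenyl boronate at both ends of the C2-symmetric trienedial.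

Step 12
Reactants: 15 (1R,2R)-4-[(1E,3E)-4-iodo-3-methylbuta-1,3-dien-1-yl]-3,3,5-trimethylcyclohex-4-ene-1,2-diol; 20 the C12 bis-boronate (3 equiv)
Product: 21 2-[(1E,3E,5E,7E,9E,11E,13E)-14-[(4R,5R)-4,5-dihydroxy-2,6,6-trimethylcyclohex-1-en-1-yl]-3,8,12-trimethyltetradeca-1,3,5,7,9,11,13-heptaen-1-yl]-4,4,5,5-tetramethyl-1,3,2-dioxaborolane
Conditions: Pd(OAc)2 (5 mol %), SPhos (10 mol %), aq NaOH (3 equiv), THF, degassed, dark, 23 °C
Reagents that add atoms: none
Why: Suzuki–Miyaura alkenyl–alkenyl coupling with retention at both partners forms C10–C11, and the threefold excess of the C2-symmetric bis-boronate should make mono-coupling dominant, the non-polar excess linchpin being recovered from the polar diol product.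

Step 13
Reactants: 21 the C26 heptaenyl pinacol boronate; 16 the sulfated C14 dienyl iodide (sodium salt)
Product: 23 (2R,3R,2'R,3'R)-nostoxanthin 3'-(hydrogen sulfate), via sodium nostoxanthin 3'-sulfate 22 (not isolated)
Conditions: Pd(OAc)2 (5 mol %), SPhos (10 mol %), aq NaOH (3 equiv), THF, degassed, dark, 23 °C; work-up with 1 equiv cold dilute aq HCl, 0 °C
Reagents that add atoms: none
Why: Zerovalent palladium (from Pd(OAc)2 and SPhos) inserts into the C10'–I bond of 16 with retention, hydroxide turns the C11' pinacol boronate of 21 into the boronate that transmetalates, and reductive elimination forms the C10'–C11' bond with retention at both alkenes, so the E,E-diene junction and with it the complete all-E undecaene appear in one operation. The closest known reaction type is the Suzuki–Miyaura coupling of polyenyl boronic esters with alkenyl iodides in aqueous base. No ring is closed and no stereocentre is created; the four carbinol centres arrive intact because the free 1,2-diol, the neopentyl hydroxyl and the alkyl sulfate monoester salt do not react with the catalyst or with aqueous hydroxide at room temperature. The selectivity needed is chemoselectivity and stereoretention: only the C–I and C–B termini may react, which is secured by fast oxidative addition at the unhindered C10' iodide and fast transmetalation at the unsubstituted C11' terminus, with oxygen and light excluded to suppress homocoupling, protodeboronation and E/Z isomerization. The sulfate anion acts as a built-in charge tag that should separate 22 from neutral by-products on reversed-phase or ion-exchange media, and one equivalent of cold dilute acid gives the hydrogen sulfate 23.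

**Compound list**

1 | 2,6-dimethylphenol | Cc1cccc(C)c1O | starting material
2 | sodium 2,6-dimethylphenoxide | Cc1cccc(C)c1[O-].[Na+] | intermediate (not isolated)
3 | 2,6,6-trimethylcyclohexa-2,4-dien-1-one | CC1=CC=CC(C)(C)C1=O | intermediate
4 | (4S,5R)-4,5-epoxy-2,6,6-trimethylcyclohex-2-en-1-one | CC1=C[C@@H]2O[C@@H]2C(C)(C)C1=O | intermediate
5 | (4R,5R)-4,5-dihydroxy-2,6,6-trimethylcyclohex-2-en-1-one | CC1=C[C@@H](O)[C@H](O)C(C)(C)C1=O | intermediate
6 | (4R,5R)-4,5-bis(tert-butyldimethylsilyloxy)-2,6,6-trimethylcyclohex-2-en-1-one | CC1=C[C@@H](O[Si](C)(C)C(C)(C)C)[C@H](O[Si](C)(C)C(C)(C)C)C(C)(C)C1=O | intermediate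
7 | lithium (4R,5R)-4,5-bis(tert-butyldimethylsilyloxy)-2,6,6-trimethylcyclohex-1-en-1-olate | CC1=C(O[Li])C(C)(C)[C@@H](O[Si](C)(C)C(C)(C)C)[C@H](O[Si](C)(C)C(C)(C)C)C1 | intermediate (not isolated)
8 | (4R,5R)-4,5-bis(tert-butyldimethylsilyloxy)-2,6,6-trimethylcyclohex-1-en-1-yl trifluoromethanesulfonate | CC1=C(OS(=O)(=O)C(F)(F)F)C(C)(C)[C@@H](O[Si](C)(C)C(C)(C)C)[C@H](O[Si](C)(C)C(C)(C)C)C1 | intermediate
9 | methyl vinyl ketone (but-3-en-2-one) | CC(=O)C=C | starting material
10 | (E)-4-[(4R,5R)-4,5-bis(tert-butyldimethylsilyloxy)-2,6,6-trimethylcyclohex-1-en-1-yl]but-3-en-2-one | CC(=O)/C=C/C1=C(C)C[C@@H](O[Si](C)(C)C(C)(C)C)[C@H](O[Si](C)(C)C(C)(C)C)C1(C)C | intermediate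
11 | diethyl (E)-4-[(4R,5R)-4,5-bis(tert-butyldimethylsilyloxy)-2,6,6-trimethylcyclohex-1-en-1-yl]buta-1,3-dien-2-yl phosphate | C=C(OP(=O)(OCC)OCC)/C=C/C1=C(C)C[C@@H](O[Si](C)(C)C(C)(C)C)[C@H](O[Si](C)(C)C(C)(C)C)C1(C)C | intermediate (not isolated)
12 | (4R,5R)-1-[(E)-but-1-en-3-yn-1-yl]-4,5-bis(tert-butyldimethylsilyloxy)-2,6,6-trimethylcyclohex-1-ene | C#C/C=C/C1=C(C)C[C@@H](O[Si](C)(C)C(C)(C)C)[C@H](O[Si](C)(C)C(C)(C)C)C1(C)C | intermediate
13 | [(1E,3E)-4-[(4R,5R)-4,5-bis(tert-butyldimethylsilyloxy)-2,6,6-trimethylcyclohex-1-en-1-yl]-2-methylbuta-1,3-dien-1-yl]dimethylalane | C[Al](C)/C=C(C)/C=C/C1=C(C)C[C@@H](O[Si](C)(C)C(C)(C)C)[C@H](O[Si](C)(C)C(C)(C)C)C1(C)C | intermediate (not isolated)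
14 | (4R,5R)-4,5-bis(tert-butyldimethylsilyloxy)-1-[(1E,3E)-4-iodo-3-methylbuta-1,3-dien-1-yl]-2,6,6-trimethylcyclohex-1-ene | I/C=C(C)/C=C/C1=C(C)C[C@@H](O[Si](C)(C)C(C)(C)C)[C@H](O[Si](C)(C)C(C)(C)C)C1(C)C | intermediate
15 | (1R,2R)-4-[(1E,3E)-4-iodo-3-methylbuta-1,3-dien-1-yl]-3,3,5-trimethylcyclohex-4-ene-1,2-diol | I/C=C(C)/C=C/C1=C(C)C[C@@H](O)[C@H](O)C1(C)C | intermediate
16 | sodium (1R,2R)-2-hydroxy-4-[(1E,3E)-4-iodo-3-methylbuta-1,3-dien-1-yl]-3,3,5-trimethylcyclohex-4-en-1-yl sulfate | I/C=C(C)/C=C/C1=C(C)C[C@@H](OS(=O)(=O)[O-])[C@H](O)C1(C)C.[Na+] | intermediate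
17 | (2E,4E,6E)-2,7-dimethylocta-2,4,6-trienedial | O=C/C(C)=C/C=C/C=C(C)/C=O | starting material
18 | bis(4,4,5,5-tetramethyl-1,3,2-dioxaborolan-2-yl)methane | CC1(C)OB(CB2OC(C)(C)C(C)(C)O2)OC1(C)C | starting material
19 | lithiated bis(4,4,5,5-tetramethyl-1,3,2-dioxaborolan-2-yl)methane | [Li]C(B1OC(C)(C)C(C)(C)O1)B1OC(C)(C)C(C)(C)O1 | intermediate (not isolated)
20 | (1E,3E,5E,7E,9E)-3,8-dimethyl-1,10-bis(4,4,5,5-tetramethyl-1,3,2-dioxaborolan-2-yl)deca-1,3,5,7,9-pentaene | CC1(C)OB(/C=C/C(C)=C/C=C/C=C(C)/C=C/B2OC(C)(C)C(C)(C)O2)OC1(C)C | intermediate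
21 | 2-[(1E,3E,5E,7E,9E,11E,13E)-14-[(4R,5R)-4,5-dihydroxy-2,6,6-trimethylcyclohex-1-en-1-yl]-3,8,12-trimethyltetradeca-1,3,5,7,9,11,13-heptaen-1-yl]-4,4,5,5-tetramethyl-1,3,2-dioxaborolane | CC1=C(/C=C/C(C)=C/C=C/C(C)=C/C=C/C=C(C)/C=C/B2OC(C)(C)C(C)(C)O2)C(C)(C)[C@@H](O)[C@H](O)C1 | intermediate
22 | sodium (2R,3R,2'R,3'R)-nostoxanthin 3'-sulfate | CC1=C(/C=C/C(C)=C/C=C/C(C)=C/C=C/C=C(C)/C=C/C=C(C)/C=C/C2=C(C)C[C@@H](OS(=O)(=O)[O-])[C@H](O)C2(C)C)C(C)(C)[C@@H](O)[C@H](O)C1.[Na+] | intermediate (not isolated)
23 | (2R,3R,2'R,3'R)-nostoxanthin 3'-(hydrogen sulfate), CNP0229621.3 | CC1=C(/C=C/C(C)=C/C=C/C(C)=C/C=C/C=C(C)/C=C/C=C(C)/C=C/C2=C(C)C[C@@H](OS(=O)(=O)O)[C@H](O)C2(C)C)C(C)(C)[C@@H](O)[C@H](O)C1 | target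

**Step count and risks**

Total step count: 13. Longest linear sequence: 11 steps (steps 1–9, 12, 13; the branch through step 10 is equally long).

Steps most likely to fail:

1. Step 2. Enantiofacial discrimination may be insufficient on a dienone that has a vinyl instead of an aryl conjugating group, and uncatalysed or enone-side oxidation may compete. The fallback replaces asymmetric catalysis by kinetic resolution and sets out from 3. Epoxidation with mCPBA/NaHCO3 in CH2Cl2 should give racemic cis-4,5-epoxy-2,6,6-trimethylcyclohex-2-en-1-one F1. Hydrolysis as in step 3 should give racemic trans-4,5-dihydroxy-2,6,6-trimethylcyclohex-2-en-1-one F2. Acylation with Burkholderia cepacia lipase and vinyl acetate in t-BuOMe at 30 °C is expected, by the empirical rule for lipase acylation of secondary alcohols (larger flank C5, medium flank C3), to acylate the (4R)-carbinol and give (4R,5R)-4-acetoxy-5-hydroxy-2,6,6-trimethylcyclohex-2-en-1-one F3, separable from the unreacted enantiomeric diol. Methanolysis (K2CO3, MeOH, 0 °C) returns to the route at 5. The configuration would be checked by Mosher ester analysis before continuing.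

2. Step 13. Protodeboronation and oxidative or photochemical degradation of the heptaenyl boronate may outrun transmetalation, and the anionic amphiphilic partner may aggregate or mix poorly with the lipophilic boronate. The fallback moves the sulfation behind the chain assembly and sets out from 21 and 15. Their neutral coupling under the step 12 conditions should give (2R,3R,2'R,3'R)-nostoxanthin F4. Sub-stoichiometric SO3·pyridine (0.8 equiv, pyridine/DMF, 0 °C; then aq NaHCO3) should sulfate one of the two equivalent unhindered C3/C3' hydroxyls. Separation by charge gives the monosulfate salt, with neutral F4 recycled, and the route is rejoined at 22, which the cold acid work-up converts to 23.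

3. Step 6. Insertion at the doubly flanked tetrasubstituted alkenyl–palladium centre may be slow, so that triflate reduction or hydrolysis and polymerization of the enone partner take over. The fallback replaces alkene insertion by alkyne coupling and directed trans-reduction and sets out from 8. Sonogashira coupling with but-3-yn-2-ol (Pd(PPh3)4, CuI, i-Pr2NH, DMF, 50 °C) should give 4-[(4R,5R)-4,5-bis(tert-butyldimethylsilyloxy)-2,6,6-trimethylcyclohex-1-en-1-yl]but-3-yn-2-ol F5 (carbinol epimers, of no consequence). Alkoxide-directed trans-hydroalumination with NaAlH2(OCH2CH2OCH3)2 in THF (0 → 23 °C) should give the (E)-allylic alcohol (E)-4-[(4R,5R)-4,5-bis(tert-butyldimethylsilyloxy)-2,6,6-trimethylcyclohex-1-en-1-yl]but-3-en-2-ol F6. Oxidation with MnO2 in CH2Cl2 returns to the route at 10.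

**Further compounds**

F1 | step 2 | racemic cis-4,5-epoxy-2,6,6-trimethylcyclohex-2-en-1-one | CC1=CC2OC2C(C)(C)C1=O
F2 | step 2 | racemic trans-4,5-dihydroxy-2,6,6-trimethylcyclohex-2-en-1-one | CC1=CC(O)C(O)C(C)(C)C1=O
F3 | step 2 | (4R,5R)-4-acetoxy-5-hydroxy-2,6,6-trimethylcyclohex-2-en-1-one | CC1=C[C@@H](OC(C)=O)[C@H](O)C(C)(C)C1=O
F4 | step 13 | (2R,3R,2'R,3'R)-nostoxanthin | CC1=C(/C=C/C(C)=C/C=C/C(C)=C/C=C/C=C(C)/C=C/C=C(C)/C=C/C2=C(C)C[C@@H](O)[C@H](O)C2(C)C)C(C)(C)[C@@H](O)[C@H](O)C1
F5 | step 6 | 4-[(4R,5R)-4,5-bis(tert-butyldimethylsilyloxy)-2,6,6-trimethylcyclohex-1-en-1-yl]but-3-yn-2-ol | CC(O)C#CC1=C(C)C[C@@H](O[Si](C)(C)C(C)(C)C)[C@H](O[Si](C)(C)C(C)(C)C)C1(C)C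
F6 | step 6 | (E)-4-[(4R,5R)-4,5-bis(tert-butyldimethylsilyloxy)-2,6,6-trimethylcyclohex-1-en-1-yl]but-3-en-2-ol | CC(O)/C=C/C1=C(C)C[C@@H](O[Si](C)(C)C(C)(C)C)[C@H](O[Si](C)(C)C(C)(C)C)C1(C)C
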